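1. Time is read here on two clocks. One is τ, the lifetime of the substrate, whose decay is pseudo-first-order after a lag. The other is T, the charge divided by the steady pace of over-reaction.

| setting | south-west | south-east | east | green | blue |
|---|---|---|---|---|---|
| substrate | 0.030 M | 0.045 M | 0.060 M | 0.060 M | 0.060 M |
| reagent in the second phase | 3 equiv | 3 equiv | 4.5 equiv | 3.00 equiv | 3.00 equiv |
| remark | run made earlier | run made earlier | run made earlier |  |  |
| time |  |  |  | 80 min | 120 min |
| volume of the second phase over the first |  |  |  | 0.25 | 0.25 |

| run | time / min | target / % | over-reacted product / % | substrate / % |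
|---|---|---|---|---|
| south-west | 10.0 | 5.4 | 0.5 | 94.8 |
| south-west | 20.0 | 11.6 | 3.9 | 83.7 |
| south-west | 30.0 | 18.5 | 9.7 | 71.6 |
| south-west | 40.0 | 23.1 | 14.9 | 60.0 |
| south-west | 50.0 | 27.3 | 21.2 | 50.7 |
| south-west | 60.0 | 29.6 | 26.7 | 44.9 |
| south-east | 10.0 | 7.6 | 0.1 | 91.0 |
| south-east | 20.0 | 19.5 | 5.0 | 75.4 |
| south-east | 30.0 | 30.7 | 9.3 | 59.5 |
| south-east | 40.0 | 37.6 | 15.6 | 46.6 |
| south-east | 50.0 | 44.4 | 19.6 | 36.4 |
| south-east | 60.0 | 46.7 | 25.4 | 28.3 |
| east | 12.0 | 18.8 | 3.2 | 78.4 |
| east | 25.0 | 44.1 | 11.5 | 45.5 |
| east | 40.0 | 57.7 | 22.9 | 20.9 |
| east | 50.0 | 57.1 | 31.0 | 12.5 |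
| east | 60.0 | 53.5 | 38.6 | 7.0 |

(readings scatter by 0.5 percentage points)

- in the second phase: reagent in the second phase; everything else is in the first
- charges count per volume of the first phase; a concentration in a rate is the amount of a species over the volume of its own phase; every rate counts per litre of the first phase
- the earlier runs hold the two phases in the same ratio of volumes as the flask asked about
- a reading or a percentage of target counts all its forms, free or not

1. which of these there is most of at the end, counted by the substrate in it, green (substrate / over-reacted product / target)
2. which of these there is most of at the end, counted by the substrate in it, blue (substrate / over-reacted product / target)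
3. final amount of the leader among these, as a percentage of the substrate charged, in green
4. final amount of the leader among these, as a percentage of the substrate charged, in blue

2. The slope of ln(substrate) gives τ of 64.2 min in south-west, 40.8 min in south-east and 19.9 min in east, so τ shortens as reagent charged per litre rises. Green and blue hold 1.33 times the reagent of south-east, so I take τ = 30.6 min, with south-east's lag of 8.47 min.

3. Over-reacted product climbs in a straight line. South-west and south-east, both at 3 equiv, climb at nearly the same percentage pace despite different charges, so together they give T = 185 min. I keep that T for green and blue, which have the same equivalents. East gives 129 min.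

4. Target gains substrate/τ and loses 1/T of the charge per minute, so it stops growing when substrate falls to θ = τ/T, the turning level 16.5 %. East has θ = 15.4 %, and its target reads 57.7 % then 57.1 % as substrate falls from 20.9 % to 12.5 %.

5. In green at 80 min, I reckon substrate at 9.67 %, below θ at 16.5 %, over-reacted product at 36.9 % and target at 53.5 %. In blue at 120 min, substrate is 2.62 %, and over-reacted product at 58.5 % leads target at 38.9 %.

6. The forecast, from “a nearly constant rate once a little target exists”, says target at 54 % in green, near my figure, and over-reacted product at 55 % in blue, below mine.

The flask gives target at 54.8 % in green and over-reacted product at 54.2 % in blue.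

    reagent in the reaction phase ⇌ reagent in the second phase, rate k1*([reagent in the reaction phase] - [reagent in the second phase]/K1) per volume of the first phase (partition coefficient = 3.70, kL = 2.80 × 10⁻⁴ s⁻¹)
    substrate + reagent in the reaction phase ⇌ target (K = 19.0 M⁻¹, k = 0.0190 M⁻¹ s⁻¹)
    reagent in the reaction phase + target → over-reacted product (k = 0.0520 M⁻¹ s⁻¹)
    crystals ⇌ target, rate k4*(cs4 - [target]) while solid is left; crystals form when [target] > cs4 (solubility = 2.50 mM, k = 0.0530 s⁻¹)

In blue, the step forming target does half of its turnover by 29.0 min, and over-reaction does half of its own by 66.8 min. Dissolved target in blue has a half-life of 7.1 min at 28.6 min, short against green's 80 min, yet crystals in blue still hold 35.5 % at 120 min. Target stands at 56.5 % with substrate at 19.9 % in blue at 60.0 min, and at 54.8 % with substrate at 11.4 % in green at 80.0 min, either side of θ. For a neighbour of blue charged with 0.24 M, the same scaling with the reagent charged makes τ a quarter as long, so I reckon θ = 4.13 %. Its substrate reaches 0.28 %, below that level, and it ends with target leading at 53.0 %.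

The data come from a simulation for an exercise; the scatter is artificial.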